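**Retrosynthetic overview**
1. Ebenfuran IV ⇐ Pd(0) de-allylation of 19 ⇐ ortho-C-prenylation at C5 of the chelated 4-hydroxy-3-formylbenzofuran 16 (prenyl goes on last, because the furan-forming step is acidic).
2. 16 ⇐ acid cyclodehydration of β-keto acetal 13. The aryl group carries two equivalent ortho oxygens, so either one closes the furan and the other becomes the free 4-OH.
3. 13 ⇐ hypervalent-iodine 1,2-aryl shift of chalcone 11, which places the future CHO carbon on C3 regiospecifically ⇐ Claisen–Schmidt condensation of aldehyde 6 with ketone 9.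
4. 6 ⇐ directed ortho-metalation/formylation of bis-MOM 5-methoxyresorcinol 3; 9 ⇐ O-allylation of 4'-hydroxy-2'-methoxyacetophenone 7.
5. Ring order: both benzene rings are bought; the furan ring is the only ring formed (step 6).

Assumption: the target has no stereocentre and no stereogenic double bond, so it is achiral and no stereocontrol is needed; the racemic intermediates 10, 13 and 15 lose their stereocentres before the target.

**Step 1**
Reactants: 1 5-methoxyresorcinol + 2 chloromethyl methyl ether
Product: 3 1-methoxy-3,5-bis(methoxymethoxy)benzene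
Conditions: MOMCl (2.5 equiv), i-Pr2NEt (3 equiv), CH2Cl2, 0 °C → rt
Reagents that add atoms: chloromethyl methyl ether COCCl
Why: Williamson-type O-alkylation (MOM protection) masks both phenols for the later basic and oxidative steps and installs two strong ortho-directing groups around C2.

**Step 2**
Reactants: 3 1-methoxy-3,5-bis(methoxymethoxy)benzene + 4 N,N-dimethylformamide
Product: 6 4-methoxy-2,6-bis(methoxymethoxy)benzaldehyde, via aryllithium 5 (not isolated)
Conditions: n-BuLi (1.2 equiv), TMEDA, THF, 0 °C, 1 h; DMF, 0 °C → rt; H2O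
Reagents that add atoms: N,N-dimethylformamide CN(C)C=O
Why: Directed ortho-metalation occurs at the carbon flanked by both OMOM groups (cooperative chelation, stronger than OMe), and formylation of the aryllithium with DMF gives the symmetric aldehyde after hydrolysis of the hemiaminal alkoxide.

**Step 3**
Reactants: 7 1-(4-hydroxy-2-methoxyphenyl)ethan-1-one + 8 allyl bromide
Product: 9 1-[4-(allyloxy)-2-methoxyphenyl]ethan-1-one
Conditions: allyl bromide (1.2 equiv), K2CO3, acetone, reflux
Reagents that add atoms: allyl bromide C=CCBr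
Why: Williamson etherification; the allyl ether survives KOH, I(III), HCl/MeOH, TsOH/HFIP and NaH, and is later removed by Pd(0) without touching the prenyl group or the aldehyde.

**Step 4**
Reactants: 6 4-methoxy-2,6-bis(methoxymethoxy)benzaldehyde + 9 1-[4-(allyloxy)-2-methoxyphenyl]ethan-1-one
Product: 11 (E)-1-[4-(allyloxy)-2-methoxyphenyl]-3-[4-methoxy-2,6-bis(methoxymethoxy)phenyl]prop-2-en-1-one, via aldol adduct 10 (not isolated)
Conditions: KOH (50% aq), EtOH, rt, 24–48 h
Reagents that add atoms: none
Why: Claisen–Schmidt aldol condensation of a methyl ketone with a non-enolisable aldehyde, with E1cB dehydration giving the thermodynamic E-enone; MOM and allyl ethers are base-stable.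

**Step 5**
Reactants: 11 (E)-chalcone + 12 methanol
Product: 13 1-[4-(allyloxy)-2-methoxyphenyl]-3,3-dimethoxy-2-[4-methoxy-2,6-bis(methoxymethoxy)phenyl]propan-1-one (racemic)
Conditions: PhI(OH)OTs (1.1 equiv), MeOH, 0 °C → rt
Reagents that add atoms: methanol CO
Why: Hypervalent-iodine oxidative chalcone rearrangement (isoflavone-type 1,2-aryl shift): I(III) activates the enone, MeOH adds at the benzylic carbon, the very electron-rich trioxygenated aryl migrates from Cβ to Cα with loss of PhI, and MeOH traps the oxocarbenium as the dimethyl acetal.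

**Step 6**
Reactants: 13 β-keto acetal + 14 water
Product: 16 2-[4-(allyloxy)-2-methoxyphenyl]-4-hydroxy-6-methoxy-1-benzofuran-3-carbaldehyde, via cyclic acetal 15 (not isolated)
Conditions: (a) 1 M HCl in MeOH, rt; evaporate; (b) p-TsOH·H2O, (CF3)2CHOH, rt
Reagents that add atoms: water O
Why: Acidic methanol removes both MOM groups and a phenol closes onto the acetal to give 15, then strong acid in HFIP reopens it and drives cyclodehydration of a phenol onto the aryl ketone to the aromatic 2-aryl-3-formylbenzofuran (the CHO oxygen comes from hydrolysis of the methyl oxocarbenium); the two phenols are equivalent, so one regioisomer forms and the other OH is left at C4.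

**Step 7**
Reactants: 16 4-hydroxybenzofuran-3-carbaldehyde + 17 prenyl bromide (1-bromo-3-methylbut-2-ene)
Product: 19 2-[4-(allyloxy)-2-methoxyphenyl]-4-hydroxy-6-methoxy-5-(3-methylbut-2-en-1-yl)-1-benzofuran-3-carbaldehyde, via sodium phenoxide 18 (not isolated)
Conditions: NaH (1.05 equiv), toluene, 0 °C → rt; prenyl bromide (1.2 equiv), rt → 50 °C
Reagents that add atoms: prenyl bromide CC(C)=CCBr
Why: Ortho-selective C-alkylation of a tight sodium phenoxide ion pair in a non-polar solvent: the metal bridges the phenoxide oxygen and the leaving bromide, delivering the prenyl group to C5, the only unsubstituted ortho carbon, and tautomerisation restores the chelated phenol.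

**Step 8**
Reactants: 19 5-prenyl allyl ether (12 methanol acts as allyl acceptor)
Product: 20 ebenfuran IV, 4-hydroxy-2-(4-hydroxy-2-methoxyphenyl)-6-methoxy-5-(3-methylbut-2-en-1-yl)-1-benzofuran-3-carbaldehyde
Conditions: Pd(PPh3)4 (5 mol %), K2CO3, MeOH, rt; aq. NH4Cl
Reagents that add atoms: none
Why: Tsuji–Trost de-allylation: Pd(0) ionises the aryl allyl ether to a π-allyl complex and the phenoxide, and methoxide captures the allyl group; the C-prenyl group, aldehyde and methyl ethers are inert.

**Compound list**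
1 | 5-methoxyresorcinol (5-methoxybenzene-1,3-diol) | COc1cc(O)cc(O)c1 | starting material
2 | chloromethyl methyl ether (MOMCl) | COCCl | starting material
3 | 1-methoxy-3,5-bis(methoxymethoxy)benzene | COCOc1cc(OC)cc(OCOC)c1 | intermediate
4 | N,N-dimethylformamide | CN(C)C=O | starting material
5 | aryllithium, [4-methoxy-2,6-bis(methoxymethoxy)phenyl]lithium, formed in situ | [Li]c1c(OCOC)cc(OC)cc1OCOC | intermediate
6 | 4-methoxy-2,6-bis(methoxymethoxy)benzaldehyde | COCOc1cc(OC)cc(OCOC)c1C=O | intermediate
7 | 1-(4-hydroxy-2-methoxyphenyl)ethan-1-one (4'-hydroxy-2'-methoxyacetophenone) | CC(=O)c1ccc(O)cc1OC | starting material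
8 | allyl bromide | C=CCBr | starting material
9 | 1-[4-(allyloxy)-2-methoxyphenyl]ethan-1-one | CC(=O)c1ccc(OCC=C)cc1OC | intermediate
10 | aldol adduct, 1-[4-(allyloxy)-2-methoxyphenyl]-3-hydroxy-3-[4-methoxy-2,6-bis(methoxymethoxy)phenyl]propan-1-one, racemic, formed in situ | COCOc1cc(OC)cc(OCOC)c1C(O)CC(=O)c1ccc(OCC=C)cc1OC | intermediate
11 | (E)-1-[4-(allyloxy)-2-methoxyphenyl]-3-[4-methoxy-2,6-bis(methoxymethoxy)phenyl]prop-2-en-1-one | COCOc1cc(OC)cc(OCOC)c1/C=C/C(=O)c1ccc(OCC=C)cc1OC | intermediate
12 | methanol | CO | starting material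
13 | 1-[4-(allyloxy)-2-methoxyphenyl]-3,3-dimethoxy-2-[4-methoxy-2,6-bis(methoxymethoxy)phenyl]propan-1-one, racemic | COC(OC)C(C(=O)c1ccc(OCC=C)cc1OC)c1c(OCOC)cc(OC)cc1OCOC | intermediate
14 | water | O | starting material
15 | cyclic acetal, [4-(allyloxy)-2-methoxyphenyl](4-hydroxy-2,6-dimethoxy-2,3-dihydro-1-benzofuran-3-yl)methanone, racemic diastereomer mixture, formed in situ | COC1Oc2cc(OC)cc(O)c2C1C(=O)c1ccc(OCC=C)cc1OC | intermediate
16 | 2-[4-(allyloxy)-2-methoxyphenyl]-4-hydroxy-6-methoxy-1-benzofuran-3-carbaldehyde | COc1cc(O)c2c(C=O)c(-c3ccc(OCC=C)cc3OC)oc2c1 | intermediate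
17 | prenyl bromide (1-bromo-3-methylbut-2-ene) | CC(C)=CCBr | starting material
18 | sodium phenoxide, sodium 2-[4-(allyloxy)-2-methoxyphenyl]-3-formyl-6-methoxy-1-benzofuran-4-olate, formed in situ | [Na+].[O-]c1cc(OC)cc2oc(-c3ccc(OCC=C)cc3OC)c(C=O)c12 | intermediate
19 | 2-[4-(allyloxy)-2-methoxyphenyl]-4-hydroxy-6-methoxy-5-(3-methylbut-2-en-1-yl)-1-benzofuran-3-carbaldehyde | COc1cc2oc(-c3ccc(OCC=C)cc3OC)c(C=O)c2c(O)c1CC=C(C)C | intermediate
20 | ebenfuran IV, 4-hydroxy-2-(4-hydroxy-2-methoxyphenyl)-6-methoxy-5-(3-methylbut-2-en-1-yl)-1-benzofuran-3-carbaldehyde (achiral) | COc1cc(O)ccc1-c1oc2cc(OC)c(CC=C(C)C)c(O)c2c1C=O | target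

**Totals**
Total step count: 8. Longest linear sequence: 7 (steps 1, 2, 4, 5, 6, 7, 8); step 3 is a one-step side branch.

**Three steps most likely to fail**

Step 7 is the weakest step, because O-prenylation and attack at C7 (para) compete with the wanted C5 alkylation. The fallback sets out from 16. Iodination ortho to the free peri-hydroxyl with benzyltrimethylammonium dichloroiodate/CaCO3 in CH2Cl2–MeOH (the free OH directs iodine to the adjacent carbon, as in 5-hydroxy-7-methoxyflavones) gives 2-[4-(allyloxy)-2-methoxyphenyl]-4-hydroxy-5-iodo-6-methoxy-1-benzofuran-3-carbaldehyde F1. Stille coupling with tributyl(3-methylbut-2-en-1-yl)stannane (Pd(PPh3)4, DMF, 90 °C) then installs the prenyl group at the iodinated carbon, and the route is rejoined at 19.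

Step 6 may give the isomeric 3-aroylbenzofuran (phenol closing on the aldehyde carbon and aromatising) instead of the 3-formyl compound. The fallback sets out from 13. Propane-1,3-dithiol/BF3·OEt2 in CH2Cl2 exchanges the dimethyl acetal for a dithiane and strips both MOM groups, leaving the ketone as the only electrophile for the freed phenol. This gives 3-(1,3-dithian-2-yl)-6-methoxy-2-[4-(allyloxy)-2-methoxyphenyl]-1-benzofuran-4-ol F2. MeI/CaCO3 in aqueous MeCN then unmasks the aldehyde, and the route is rejoined at 16.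

Step 5 may suffer from ring iodination or over-oxidation of the very electron-rich arenes, or premature MOM loss caused by the TsOH released. The fallback sets out from 11. Weitz–Scheffer epoxidation (H2O2, NaOH, MeOH–THF) gives the trans-epoxy ketone rac-[(2R*,3S*)-3-[4-methoxy-2,6-bis(methoxymethoxy)phenyl]oxiran-2-yl][4-(allyloxy)-2-methoxyphenyl]methanone F3. BF3·OEt2 (CH2Cl2, −40 °C) then opens it to the benzylic cation and triggers the House–Meinwald 1,2-acyl shift to 3-[4-(allyloxy)-2-methoxyphenyl]-2-[4-methoxy-2,6-bis(methoxymethoxy)phenyl]-3-oxopropanal F4. Under the step 6 conditions F4 passes through 15, and the route is rejoined at 16.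

**Further compounds**
F1 | step 7 | 2-[4-(allyloxy)-2-methoxyphenyl]-4-hydroxy-5-iodo-6-methoxy-1-benzofuran-3-carbaldehyde | COc1cc2oc(-c3ccc(OCC=C)cc3OC)c(C=O)c2c(O)c1I
F2 | step 6 | 3-(1,3-dithian-2-yl)-6-methoxy-2-[4-(allyloxy)-2-methoxyphenyl]-1-benzofuran-4-ol | COc1cc(O)c2c(C3SCCCS3)c(-c3ccc(OCC=C)cc3OC)oc2c1
F3 | step 5 | rac-[(2R*,3S*)-3-[4-methoxy-2,6-bis(methoxymethoxy)phenyl]oxiran-2-yl][4-(allyloxy)-2-methoxyphenyl]methanone (trans, one enantiomer drawn) | O=C([C@@H]1O[C@H]1c1c(OCOC)cc(OC)cc1OCOC)c1ccc(OCC=C)cc1OC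
F4 | step 5 | 3-[4-(allyloxy)-2-methoxyphenyl]-2-[4-methoxy-2,6-bis(methoxymethoxy)phenyl]-3-oxopropanal (racemic) | O=CC(C(=O)c1ccc(OCC=C)cc1OC)c1c(OCOC)cc(OC)cc1OCOC
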